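The numbers in the tables stem from a simulated flask from invented constants; the scatter is artificial.

Amounts come first. After 30.0 min the target reads 17.0 mM in oak, 24.7 mM in alder and 17.1 mM in cedar, although cedar holds ten times the substrate of oak. Coupling partner is the limiting reagent in alder and cedar.

| run | time / min | target / % | isomer of the product / % |
|---|---|---|---|
| oak | 2.50 | 5 | 0 |
| oak | 4.00 | 8 | 0 |
| oak | 8.00 | 12 | 0 |
| oak | 15.0 | 23 | 2 |
| oak | 30.0 | 31 | 1 |
| alder | 2.50 | 3 | 1 |
| alder | 8.00 | 4 | 0 |
| alder | 12.0 | 10 | 1 |
| alder | 20.0 | 11 | 2 |
| alder | 30.0 | 13 | 0 |
| cedar | 2.50 | 0 | 0 |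
| cedar | 4.00 | 0 | 0 |
| cedar | 8.00 | 0 | 0 |
| cedar | 15.0 | 4 | 4 |
| cedar | 30.0 | 3 | 1 |

(readings scatter by 2 percentage points)

The next series keeps coupling partner and protic impurity as they were, spreads the substrate and reads at one time. The decision is whether the substrate charge can be chosen without regard to the share of target.

| flask | substrate | coupling partner | protic impurity | remark | time |
|---|---|---|---|---|---|
| oak | 0.055 M | 0.055 M | 1 mM | run made earlier |  |
| alder | 0.19 M | 0.055 M | 1 mM | run made earlier |  |
| cedar | 0.57 M | 0.055 M | 1 mM | run made earlier |  |
| spring | 0.050 M | 0.0550 M | 1.00 mM |  | 40 min |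
| dawn | 0.10 M | 0.0550 M | 1.00 mM |  | 40 min |
| dusk | 0.20 M | 0.0550 M | 1.00 mM |  | 40 min |
| autumn | 0.40 M | 0.0550 M | 1.00 mM |  | 40 min |
| noon | 0.80 M | 0.0550 M | 1.00 mM |  | 40 min |

* share of target in all that became target or isomer of the product for spring, dawn, dusk, autumn, noon, in this order
* how that number moves from the first to the last of them (falls all the way / rises all the way / falls, then rises / hardly changes / rises, then falls)

- on the list of suspects stand: 2 coupling partner -> homo dimer; target <-> isomer of the product; coupling partner + protic impurity -> quenched reagent; intermediate <-> target + by-product; substrate + coupling partner <-> intermediate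
- "hardly changes" means that all values lie within two and a half points (for a concentration: within two and a half percent of the largest)

On the list of suspects the isomer of the product has one source, the target, by a first-order step. That step carries no substrate term, and the reckoning here takes [isomer]/[target] to grow in proportion to time in each flask. The isomer clock, the gain of [isomer]/[target] per minute, comes from the readings from 15.0 min on: the isomer readings are summed and divided by the summed products of target and time. The isomer sum is 10.0%, with a scatter of 2 percentage points on each reading, so the clock is a loose reading: 0.00491 min⁻¹. At 40 min it gives a reckoned share of 83.6%, with no term for the substrate charge. For the share of target this reckoning therefore leaves the substrate charge open, and the series runs as listed.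

The forecast differs from this reckoning in level and agrees in shape, with 95.5% at spring, 95% at noon and hardly changes, on the ground that “Substrate therefore sets how much target forms, not how it divides between target and isomer.”

The flask gives 87.7%, 87.3%, 86.9%, 86.7% and 86.6%: hardly changes.

    2 coupling partner → homo dimer (k = 0.140 L mol⁻¹ min⁻¹)
    target ⇌ isomer of the product (K = 0.270, k = 0.00790 min⁻¹)
    coupling partner + protic impurity → quenched reagent (k = 12.0 L mol⁻¹ min⁻¹)
    intermediate ⇌ target + by-product (K = 0.0530 M, k = 0.0450 min⁻¹)
    substrate + coupling partner ⇌ intermediate (K = 28.0 L mol⁻¹, k = 12.0 L mol⁻¹ min⁻¹)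

Spring stands 4.1 points above the reckoned 83.6%. At 40.0 min in spring, target is still made 2.48 times faster than it is used up, each step taken net. The clock has no substrate term, so the same 83.6% stands for noon, at 16.0 times the substrate of spring. After 40.0 min noon holds target at 3.57% and isomer of the product at 0.555% of the substrate charged, a share of 86.6%.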